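## Structural features

The target 26 is a 14-membered carbocycle of the cembrane type, numbered from C1 (isopropenyl carbon) through C2 and C3 to C4(Me)=C5, C6, C7=C8(Me), C9(OH), C10, C11, C12(CH2OAc)=C13 and C14(OAc), which closes back to C1. All three ring alkenes are trisubstituted: C4=C5 is E, C7=C8 is Z, and in C12=C13 the ring carbons C11 and C14 are cis, which makes this alkene E by the sequence rule because the acetoxymethyl group outranks C11. The stereocentres C1 (R) and C14 (S) are neighbours and stand anti to each other, whereas C9 (S) is an isolated allylic carbinol five ring bonds away from C14, so it cannot be set by relay from them. Fragile elements are the doubly allylic C6 methylene of the skipped C4=C5/C7=C8 diene, the two allylic acetates, which zerovalent palladium can ionise, and the free allylic C9 hydroxyl. The real difficulty is to close a 14-membered ring without disturbing three defined alkene geometries and to build the remote C9 centre and the C1/C14 pair under reagent control. The key step exploits the fact that C6 is bonded to the sp2 carbons C5 and C7: C4–C5–C6 is an allyl unit and C7 an alkenyl carbon, so the C6–C7 bond is the natural product of an allyl–alkenyl cross-coupling. This bond lies far from C1, C9 and C14, so ring closure there cannot epimerise any stereocentre.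

## Logic of the disconnections

26 ⇒ 25 ⇒ 24 ⇒ 23. Cut: the two acyl C–O bonds at O14 and at the oxygen of the C12 hydroxymethyl group, after exchanging O9–H for O9–Si. Reason: allylic acetates would be ionised by the zerovalent palladium of the ring closure, and three free hydroxyls could not be told apart by an acylating agent. Gain: 23 holds the two future acetate oxygens under one labile silyl type and O9 under a more robust one, so the endgame is pure protecting-group chemistry. Demand: mild acid must remove two triethylsilyl ethers and spare the secondary allylic tert-butyldimethylsilyl ether, and the final fluoride step must not touch the acetates.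

23 ⇒ 22. Cut: C6–C7, the bond between the allyl unit C4–C6 and the alkenyl carbon C7. Reason: it is the only ring bond whose formation is an sp3–sp2 cross-coupling remote from every stereocentre. Gain: the ring opens to a linear chain in which all stereocentres and alkene geometries are already in place; 22 and 23 carry the same descriptors as 26 (1R, 9S, 14S; 4E, 7Z, 12E), so neither needs correcting. Demand: coupling at the primary terminus C6, retention of 4E and 7Z, and cyclisation ahead of oligomerisation.

22 ⇒ 20 ⇒ 19 ⇒ 18. Cut: C6–Cl back to C6–OH and C6–OAc, and the O14–Si bond. Reason: no stannylation method tolerates an allylic chloride, so the tin group must already be present and the chloride is made last from a masked alcohol. O14 is silylated because a free C14 hydroxyl could attack the C4 terminus of the π-allyl complex and form a tetrahydropyran. Gain: 18 is the direct product of the fragment union. Demand: acetate cleavage and chlorination must spare the alkenylstannane and two triethylsilyl ethers, and chlorination must not transpose the allyl system.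

18 ⇒ 3 + 16. Cut: C1–C14. Reason: the bond joins the two adjacent stereocentres, and a γ-selective allylmetal addition to an aldehyde forms it, sets both centres and unveils the isopropenyl group at once. Gain: a C10 allylic bromide 3 that already contains the E-C4=C5 alkene, and the enal 16. Demand: anti diastereoselectivity from the E-allylmetal and reagent-controlled facial selectivity, since the only stereocentre of 16 (C9) is too far away to help.

16 ⇒ 15 ⇒ 9 + 13. Cut: C11–C12, an sp3–sp2 bond at the trisubstituted alkene, after returning the C14 aldehyde to the alcohol. Reason: a stereodefined alkenyl iodide at C12 transfers its geometry with retention, which is the safest way to place C11 cis to C14. Gain: two small pieces, each carrying one element of stereochemistry. Demand: the coupling must use boron at C11 and leave the tin at C7 alone.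

9 ⇒ 8 ⇒ 7 ⇒ 6 ⇒ 4. Cut: C9–C10 (vinyl addition to an aldehyde), then C8–CH3 and C7–Sn across the alkyne of 4. Reason: hydroxyl-directed anti-carbometalation is the one reliable way to put tin cis to the carbinol carbon on a methyl-bearing alkene. Gain: the whole C7–C11 unit comes from 4, a methyl Grignard and a vinyl Grignard. Demand: enantioselective vinyl transfer to set C9, and survival of the Z-enal geometry.

13 ⇒ 11 ⇒ 10. Cut: C12–I and C13–H across the alkyne, and one O–Si bond. Reason: hydroxyl-directed trans-hydroalumination puts the iodine cis to the free carbinol carbon, which later becomes C14, and the silyl group marks the other oxygen as the future C12 hydroxymethyl. Gain: the symmetrical diol 10. Demand: clean monosilylation and regioselective iodination.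

3 ⇒ 2 ⇒ 1. Cut: C–Br, then the allylic C–O bond at the E-methyl group. Reason: 1 already holds C1–C6, the C4 methyl and the E-C4=C5 alkene. Gain: two steps to the allyl donor. Demand: site-selective allylic oxidation at the terminal E-methyl group.

## Other disconnections considered

Alternative 1: The cut is C1–C14 by retro-[2,3]-Wittig, leading from the 14-membered propargylic alcohol A1 back to the 17-membered propargyl allyl ether A2. In the forward step a chiral lithium amide would remove a propargylic O–CH2 proton of A2, the carbanion would bond to C1 through a five-membered envelope transition state, and the ring would contract by three atoms with release of the isopropenyl group. In its favour, one operation would create the carbocycle, the isopropenyl group and both adjacent stereocentres, and the precursor ring is a macrocyclic ether that is easy to close; on this point the alternative is the better plan, since the key step of the chosen route creates no stereocentre. Against it, the chiral base must discriminate diastereotopic protons in a substrate whose only stereocentre (C9) is remote, and the strong base meets the doubly allylic C6 protons. A1 also lacks the C12 hydroxymethyl group: hydrogen would have to be added to C13 and carbon to C12 in a syn sense, with the carbon on the alkyne terminus distal to the C14 hydroxyl, a pattern that the usual hydroxyl-directed alkyne functionalisations would not be expected to deliver. The chosen route fixes that alkene geometry early and stereospecifically in 13. In reagent-controlled setting of C1/C14 the two plans are equal. In step count the alternative would probably be longer because of the alkyne elaboration.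

Alternative 2: The cut is C1–C2 by retro-Ireland–Claisen, leading from the ring acid A3 back to the 18-membered lactone A4. In the forward step the silyl ketene acetal of A4 would undergo a [3,3] shift that forms C1–C2, releases the isopropenyl group and contracts the ring by four atoms. In its favour, macrolactonisation is among the most dependable ring closures and needs no tin; here the alternative is the better plan on ring-closing reliability and reagent toxicity, and the C2 configuration is irrelevant. Against it, the configuration at C1 would depend only on the facial bias exerted by the neighbouring C14 silyloxy centre and on the lactone conformation, with no reagent control available, whereas the chosen route sets C1 and C14 together through a closed transition state. The carboxyl group of A3 is also extraneous and would have to be removed by a radical decarboxylation next to two alkenes. Mechanistically the alternative is a concerted pericyclic step against a catalytic cross-coupling. In step economy it costs about three more operations (lactonisation, rearrangement, decarboxylation) than the single ring-closing step from 22 to 23.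

Alternative 3: The cut is C12=C13 by a retro-Horner–Wadsworth–Emmons reaction, leading from the macrocyclic enoate A5 back to the seco aldehyde phosphonate A6, whose C1 centre would come from (S)-limonene A7. In the forward step LiCl and an amine base would generate the phosphonate anion of A6, which adds to the C13 aldehyde and eliminates phosphate to close the ring. In its favour, the thermodynamically preferred E-enoate has exactly the geometry needed (ester trans to C14) and its ester carbon becomes the C12 hydroxymethyl group; C1 is taken from the chiral pool without an asymmetric reagent, and the route is tin-free. On those two points the alternative is the better plan. Against it, the C13 aldehyde of A6 carries the silyloxy stereocentre C14 in the α-position and could epimerise under the basic conditions. The C14 oxygen must first be introduced next to C1 with control, and an α-branched phosphonate reacting with an α-branched aldehyde is a slow combination for a macrocyclisation. The E-C4=C5 alkene, which 1 supplies ready-made in the chosen route, would have to be built from the methyl ketone that ring cleavage of A7 leaves, and olefination of methyl ketones gives poor geometric control; A7 is also the less common limonene enantiomer. In step count the two plans would be similar; the chosen plan is mechanistically safer for the stereocentres because its ring closure is neutral and remote from them.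

Key step: step 15

Remark on the chemistry: the facial sense of the chiral ligands in steps 5 and 11 is assigned by analogy with simpler aldehydes; should a model run show the opposite sense, the antipodal ligand is taken and nothing else changes.

## Route

Step 1
Reactants: 1 geranyl acetate
Product: 2 (2E,6E)-8-hydroxy-3,7-dimethylocta-2,6-dien-1-yl acetate
Conditions: SeO2 (0.1 equiv), t-BuOOH (3 equiv), salicylic acid (0.1 equiv), CH2Cl2, 0 °C → rt
Reagents that add atoms: selenium dioxide, O=[Se]=O (catalytic oxygen carrier); tert-butyl hydroperoxide, CC(C)(C)OO (terminal oxygen source)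
Why: Allylic oxidation by ene reaction and [2,3]-sigmatropic shift goes to the E-methyl group of the electron-rich terminal alkene, while the alkene next to the acetate is deactivated. Any over-oxidised enal is removed by chromatography.

Step 2
Reactants: 2 (2E,6E)-8-hydroxy-3,7-dimethylocta-2,6-dien-1-yl acetate
Product: 3 (2E,6E)-8-bromo-3,7-dimethylocta-2,6-dien-1-yl acetate
Conditions: CBr4, PPh3, CH2Cl2, 0 °C
Reagents that add atoms: carbon tetrabromide, BrC(Br)(Br)Br
Why: Appel bromination of a primary allylic alcohol proceeds by SN2 displacement of the oxyphosphonium ion at 0 °C without allylic transposition; the acetate is inert.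

Step 3
Reactants: 4 propargyl alcohol
Product: 6 (2Z)-2-methyl-3-(tributylstannyl)prop-2-en-1-ol, via vinylmagnesium alkoxide 5 (not isolated)
Conditions: MeMgBr (2.5 equiv), CuI (0.1 equiv), THF, −10 °C → rt; then Bu3SnCl (1.6 equiv), 0 °C → rt; aq. NH4Cl
Reagents that add atoms: methylmagnesium bromide, C[Mg]Br; tributyltin chloride, CCCC[Sn](Cl)(CCCC)CCCC
Why: Copper-catalysed anti-carbomagnesiation of the magnesium propargyl alkoxide puts the methyl group on the future C8 and magnesium on C7 inside a five-membered chelate. Quenching this alkenyl Grignard with the chlorostannane therefore fixes tin cis to the carbinol carbon, the 7Z geometry of the target.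

Step 4
Reactants: 6 (2Z)-2-methyl-3-(tributylstannyl)prop-2-en-1-ol
Product: 7 (2Z)-2-methyl-3-(tributylstannyl)prop-2-enal
Conditions: activated MnO2 (15 equiv), CH2Cl2, rt, dark
Reagents that add atoms: none
Why: Heterogeneous allylic oxidation under neutral conditions, with no acid or base that would isomerise the Z-enal or cleave the C–Sn bond.

Step 5
Reactants: 7 (2Z)-2-methyl-3-(tributylstannyl)prop-2-enal
Product: 8 (3S,4Z)-4-methyl-5-(tributylstannyl)penta-1,4-dien-3-ol
Conditions: (CH2=CH)2Zn [from CH2=CHMgBr (2 equiv) and ZnCl2 (1 equiv), THF; magnesium salts precipitated with 1,4-dioxane], (−)-MIB [(2S)-3-exo-morpholinoisoborneol, 10 mol%], toluene, −20 → 0 °C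
Reagents that add atoms: vinylmagnesium bromide, C=C[Mg]Br
Why: Amino-alcohol-catalysed addition of an alkenylzinc reagent to an aldehyde; the chiral zinc alkoxide of the ligand should deliver the vinyl group to the Si face and set C9 as S. α-Branched enals are among the best substrates for this reaction type, and removal of the magnesium salts suppresses the racemic background addition.

Step 6
Reactants: 8 (3S,4Z)-4-methyl-5-(tributylstannyl)penta-1,4-dien-3-ol
Product: 9 (3S,4Z)-3-(tert-butyldimethylsilyloxy)-4-methyl-5-(tributylstannyl)penta-1,4-diene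
Conditions: TBSCl, imidazole, DMF, rt
Reagents that add atoms: tert-butyldimethylsilyl chloride, CC(C)(C)[Si](C)(C)Cl
Why: Standard silylation; the basic medium avoids ionisation of the doubly allylic carbinol and protodestannylation.

Step 7
Reactants: 10 but-2-yne-1,4-diol
Product: 11 4-(triethylsilyloxy)but-2-yn-1-ol
Conditions: TESCl (1.0 equiv), imidazole (1.2 equiv), 10 (4 equiv), DMF, 0 °C
Reagents that add atoms: chlorotriethylsilane, CC[Si](Cl)(CC)CC
Why: Statistical monosilylation; the excess of the cheap, water-soluble diol suppresses the bis-ether and is washed out.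

Step 8
Reactants: 11 4-(triethylsilyloxy)but-2-yn-1-ol
Product: 13 (2Z)-3-iodo-4-(triethylsilyloxy)but-2-en-1-ol, via cyclic alkenylalanate 12 (not isolated)
Conditions: NaAlH2(OCH2CH2OCH3)2 (1.6 equiv), THF, 0 °C → rt; then I2 (1.5 equiv), THF, −78 → 0 °C
Reagents that add atoms: iodine, II
Why: Hydroxyl-directed trans-hydroalumination delivers hydride to the future C13 and aluminium to C12 in a five-membered alanate. Iodine replaces aluminium with retention, so iodine stands cis to the free carbinol carbon (future C14), which fixes the C12=C13 geometry.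

Step 9
Reactants: 9 (3S,4Z)-3-(tert-butyldimethylsilyloxy)-4-methyl-5-(tributylstannyl)penta-1,4-diene; 13 (2Z)-3-iodo-4-(triethylsilyloxy)but-2-en-1-ol
Product: 15 (2E,6S,7Z)-6-(tert-butyldimethylsilyloxy)-7-methyl-3-[(triethylsilyloxy)methyl]-8-(tributylstannyl)octa-2,7-dien-1-ol, via alkyl-9-BBN borane 14 (not isolated)
Conditions: 9 (1.2 equiv), 9-BBN-H (1.3 equiv), THF, 0 °C → rt; then 13, PdCl2(dppf) (5 mol%), aq. K3PO4 (3 M), DMF, rt
Reagents that add atoms: none
Why: B-alkyl Suzuki–Miyaura coupling: 9-BBN adds only to the terminal vinyl group, and the alkenyl iodide couples with retention, which places C11 cis to C14. Under copper-free, arsine-free conditions at room temperature the base-activated borate should transmetalate much faster than the neutral, hindered alkenylstannane, so the tin group should survive.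

Step 10
Reactants: 15 (2E,6S,7Z)-6-(tert-butyldimethylsilyloxy)-7-methyl-3-[(triethylsilyloxy)methyl]-8-(tributylstannyl)octa-2,7-dien-1-ol
Product: 16 (2E,6S,7Z)-6-(tert-butyldimethylsilyloxy)-7-methyl-3-[(triethylsilyloxy)methyl]-8-(tributylstannyl)octa-2,7-dienal
Conditions: activated MnO2 (15 equiv), CH2Cl2, rt
Reagents that add atoms: none
Why: Chemoselective oxidation of the only free, primary allylic alcohol; silyl ethers and the stannane are inert, and the neutral conditions keep the enal geometry.

Step 11
Reactants: 3 (2E,6E)-8-bromo-3,7-dimethylocta-2,6-dien-1-yl acetate; 16 (2E,6S,7Z)-6-(tert-butyldimethylsilyloxy)-7-methyl-3-[(triethylsilyloxy)methyl]-8-(tributylstannyl)octa-2,7-dienal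
Product: 18 (2E,6R,7S,8E,12S,13Z)-12-(tert-butyldimethylsilyloxy)-7-hydroxy-3,13-dimethyl-6-(prop-1-en-2-yl)-9-[(triethylsilyloxy)methyl]-14-(tributylstannyl)tetradeca-2,8,13-trien-1-yl acetate, via allylchromium dichloride 17 (not isolated)
Conditions: CrCl2 (4 equiv), chiral oxazoline–sulfonamide ligand (4.4 equiv, the antipode that directs attack to the Re face of C14), Et3N (4.4 equiv), THF, rt, 1 h; then 16 and 3 (1.5 equiv), 0 °C → rt; aq. sodium serinate work-up
Reagents that add atoms: none
Why: Asymmetric Nozaki–Hiyama–Kishi-type allylation: divalent chromium turns the allylic bromide into an allylchromium species that adds through its γ-carbon in a closed six-membered chair transition state. The E-configured γ-substituent gives the anti C1/C14 pair and unveils the isopropenyl group, and the ligand on chromium selects the Re face of the aldehyde (C14 S, hence C1 R). Acetate, silyl ethers and the alkenylstannane are inert to CrCl2 in the absence of nickel.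

Step 12
Reactants: 18 (2E,6R,7S,8E,12S,13Z)-12-(tert-butyldimethylsilyloxy)-7-hydroxy-3,13-dimethyl-6-(prop-1-en-2-yl)-9-[(triethylsilyloxy)methyl]-14-(tributylstannyl)tetradeca-2,8,13-trien-1-yl acetate
Product: 19 (2E,6R,7S,8E,12S,13Z)-12-(tert-butyldimethylsilyloxy)-3,13-dimethyl-6-(prop-1-en-2-yl)-7-(triethylsilyloxy)-9-[(triethylsilyloxy)methyl]-14-(tributylstannyl)tetradeca-2,8,13-trien-1-yl acetate
Conditions: TESCl, imidazole, DMAP (cat.), DMF, rt
Reagents that add atoms: chlorotriethylsilane, CC[Si](Cl)(CC)CC
Why: Silylation of the secondary allylic alcohol under basic conditions that spare the stannane and the acetate; the silyl ether later blocks attack of O14 on the π-allyl complex.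

Step 13
Reactants: 19 (2E,6R,7S,8E,12S,13Z)-12-(tert-butyldimethylsilyloxy)-3,13-dimethyl-6-(prop-1-en-2-yl)-7-(triethylsilyloxy)-9-[(triethylsilyloxy)methyl]-14-(tributylstannyl)tetradeca-2,8,13-trien-1-yl acetate
Product: 20 (2E,6R,7S,8E,12S,13Z)-12-(tert-butyldimethylsilyloxy)-3,13-dimethyl-6-(prop-1-en-2-yl)-7-(triethylsilyloxy)-9-[(triethylsilyloxy)methyl]-14-(tributylstannyl)tetradeca-2,8,13-trien-1-ol
Conditions: i-Bu2AlH (2.5 equiv), CH2Cl2, −78 °C; Rochelle salt work-up
Reagents that add atoms: none
Why: Reductive cleavage of the acetate at low temperature frees the C6 hydroxyl without the basic methanol that could loosen the primary triethylsilyl ether; the stannane and the alkenes do not react.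

Step 14
Reactants: 20 (2E,6R,7S,8E,12S,13Z)-12-(tert-butyldimethylsilyloxy)-3,13-dimethyl-6-(prop-1-en-2-yl)-7-(triethylsilyloxy)-9-[(triethylsilyloxy)methyl]-14-(tributylstannyl)tetradeca-2,8,13-trien-1-ol
Product: 22 (2E,6R,7S,8E,12S,13Z)-12-(tert-butyldimethylsilyloxy)-1-chloro-3,13-dimethyl-6-(prop-1-en-2-yl)-7-(triethylsilyloxy)-9-[(triethylsilyloxy)methyl]-14-(tributylstannyl)tetradeca-2,8,13-triene, via allylic mesylate 21 (not isolated)
Conditions: MsCl (1.3 equiv), Et3N (1.6 equiv), CH2Cl2, −40 °C; then LiCl (5 equiv), THF, −40 → 0 °C
Reagents that add atoms: lithium chloride, [Li+].[Cl-] (chloride source; chloride freed from methanesulfonyl chloride, CS(=O)(=O)Cl, joins the same pool)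
Why: Mesylation followed by SN2 displacement with chloride converts the primary allylic alcohol into the chloride without allylic transposition. No electrophilic halogen is present that could cleave the C–Sn bond.

Step 15
Reactants: 22 (2E,6R,7S,8E,12S,13Z)-12-(tert-butyldimethylsilyloxy)-1-chloro-3,13-dimethyl-6-(prop-1-en-2-yl)-7-(triethylsilyloxy)-9-[(triethylsilyloxy)methyl]-14-(tributylstannyl)tetradeca-2,8,13-triene
Product: 23 (1R,4E,7Z,9S,12E,14S)-9-(tert-butyldimethylsilyloxy)-4,8-dimethyl-1-(prop-1-en-2-yl)-14-(triethylsilyloxy)-12-[(triethylsilyloxy)methyl]cyclotetradeca-4,7,12-triene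
Conditions: Pd2(dba)3·CHCl3 (10 mol%), AsPh3 (40 mol%), i-Pr2NEt (2 equiv), degassed THF, 50 °C, 22 added over 10 h to a final 1 mM
Reagents that add atoms: none
Why: Zerovalent palladium ionises the primary allylic chloride to a π-allylpalladium chloride spanning C4–C6, and the weakly bound AsPh3 leaves a coordination site free for the slow transmetalation. The Z-alkenylstannane at C7 transmetalates with retention of geometry, and reductive elimination joins C7 to the primary terminus C6. The closest known reaction type is the palladium-catalysed coupling of allylic halides with alkenylstannanes, which is established for closing macrocyclic 1,4-dienes. The 14-membered ring closes by intramolecular cross-coupling through a large palladacycle, and high dilution with slow addition favours cyclisation over oligomerisation. No stereocentre is formed, and C1, C9 and C14 are remote and untouched. Coupling at C6 and not at the tertiary terminus C4 follows from the steric bias of the trisubstituted allyl unit. The 4E geometry should be kept because the syn π-allyl complex from the E-chloride couples faster than it isomerises, and the 7Z geometry because transmetalation is stereoretentive. The neutral conditions leave the three silyl ethers intact, and the silyl group on O14 blocks attack of that oxygen on C4.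

Step 16
Reactants: 23 (1R,4E,7Z,9S,12E,14S)-9-(tert-butyldimethylsilyloxy)-4,8-dimethyl-1-(prop-1-en-2-yl)-14-(triethylsilyloxy)-12-[(triethylsilyloxy)methyl]cyclotetradeca-4,7,12-triene
Product: 24 (1R,4E,7Z,9S,12E,14S)-9-(tert-butyldimethylsilyloxy)-12-(hydroxymethyl)-4,8-dimethyl-1-(prop-1-en-2-yl)cyclotetradeca-4,7,12-trien-14-ol
Conditions: PPTS (0.2 equiv), MeOH/CH2Cl2 (3:1), 0 °C → rt
Reagents that add atoms: none
Why: Mild acid methanolysis removes triethylsilyl ethers far faster than the secondary tert-butyldimethylsilyl ether, and is too weak to ionise the allylic alcohols or move the skipped diene.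

Step 17
Reactants: 24 (1R,4E,7Z,9S,12E,14S)-9-(tert-butyldimethylsilyloxy)-12-(hydroxymethyl)-4,8-dimethyl-1-(prop-1-en-2-yl)cyclotetradeca-4,7,12-trien-14-ol
Product: 25 (1R,4E,7Z,9S,12E,14S)-12-(acetoxymethyl)-9-(tert-butyldimethylsilyloxy)-4,8-dimethyl-1-(prop-1-en-2-yl)cyclotetradeca-4,7,12-trien-14-yl acetate
Conditions: Ac2O (4 equiv), pyridine, DMAP (cat.), CH2Cl2, rt
Reagents that add atoms: acetic anhydride, CC(=O)OC(C)=O
Why: DMAP-catalysed acylation acetylates the primary and the hindered secondary hydroxyl together; O9 is still silylated, so no selectivity problem arises.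

Step 18
Reactants: 25 (1R,4E,7Z,9S,12E,14S)-12-(acetoxymethyl)-9-(tert-butyldimethylsilyloxy)-4,8-dimethyl-1-(prop-1-en-2-yl)cyclotetradeca-4,7,12-trien-14-yl acetate
Product: 26 (1R,4E,7Z,9S,12E,14S)-12-(acetoxymethyl)-9-hydroxy-4,8-dimethyl-1-(prop-1-en-2-yl)cyclotetradeca-4,7,12-trien-14-yl acetate
Conditions: HF·pyridine, pyridine, THF, 0 °C → rt
Reagents that add atoms: none
Why: Buffered fluoride cleaves the Si–O9 bond without the basicity that could cleave or shift the acetates; the remote acetates cannot migrate to O9.

## Compound list

1 | geranyl acetate | CC(C)=CCC/C(C)=C/COC(C)=O | starting material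
2 | (2E,6E)-8-hydroxy-3,7-dimethylocta-2,6-dien-1-yl acetate | CC(=O)OC/C=C(\C)CC/C=C(\C)CO | intermediate
3 | (2E,6E)-8-bromo-3,7-dimethylocta-2,6-dien-1-yl acetate | CC(=O)OC/C=C(\C)CC/C=C(\C)CBr | intermediate
4 | propargyl alcohol | C#CCO | starting material
5 | bromomagnesium (2Z)-3-(bromomagnesio)-2-methylprop-2-en-1-olate (chelated alkenyl Grignard) | C/C(CO[Mg]Br)=C/[Mg]Br | intermediate
6 | (2Z)-2-methyl-3-(tributylstannyl)prop-2-en-1-ol | C/C(CO)=C/[Sn](CCCC)(CCCC)CCCC | intermediate
7 | (2Z)-2-methyl-3-(tributylstannyl)prop-2-enal | C/C(C=O)=C/[Sn](CCCC)(CCCC)CCCC | intermediate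
8 | (3S,4Z)-4-methyl-5-(tributylstannyl)penta-1,4-dien-3-ol | C=C[C@H](O)/C(C)=C\[Sn](CCCC)(CCCC)CCCC | intermediate
9 | (3S,4Z)-3-(tert-butyldimethylsilyloxy)-4-methyl-5-(tributylstannyl)penta-1,4-diene | C=C[C@H](O[Si](C)(C)C(C)(C)C)/C(C)=C\[Sn](CCCC)(CCCC)CCCC | intermediate
10 | but-2-yne-1,4-diol | OCC#CCO | starting material
11 | 4-(triethylsilyloxy)but-2-yn-1-ol | OCC#CCO[Si](CC)(CC)CC | intermediate
12 | sodium 2,2-bis(2-methoxyethoxy)-3-[(triethylsilyloxy)methyl]-2,5-dihydro-1,2-oxaluminol-2-uide (cyclic alkenylalanate) | [Na+].COCCO[Al-]1(OCCOC)OCC=C1CO[Si](CC)(CC)CC | intermediate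
13 | (2Z)-3-iodo-4-(triethylsilyloxy)but-2-en-1-ol | OC/C=C(\I)CO[Si](CC)(CC)CC | intermediate
14 | 9-[(3S,4Z)-3-(tert-butyldimethylsilyloxy)-4-methyl-5-(tributylstannyl)pent-4-en-1-yl]-9-borabicyclo[3.3.1]nonane | C1CCC2CCCC1B2CC[C@H](O[Si](C)(C)C(C)(C)C)/C(C)=C\[Sn](CCCC)(CCCC)CCCC | intermediate
15 | (2E,6S,7Z)-6-(tert-butyldimethylsilyloxy)-7-methyl-3-[(triethylsilyloxy)methyl]-8-(tributylstannyl)octa-2,7-dien-1-ol | OC/C=C(CO[Si](CC)(CC)CC)\CC[C@H](O[Si](C)(C)C(C)(C)C)/C(C)=C\[Sn](CCCC)(CCCC)CCCC | intermediate
16 | (2E,6S,7Z)-6-(tert-butyldimethylsilyloxy)-7-methyl-3-[(triethylsilyloxy)methyl]-8-(tributylstannyl)octa-2,7-dienal | O=C/C=C(CO[Si](CC)(CC)CC)\CC[C@H](O[Si](C)(C)C(C)(C)C)/C(C)=C\[Sn](CCCC)(CCCC)CCCC | intermediate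
17 | [(2E,6E)-8-acetoxy-2,6-dimethylocta-2,6-dien-1-yl]chromium dichloride (trivalent chromium) | CC(=O)OC/C=C(\C)CC/C=C(\C)C[Cr](Cl)Cl | intermediate
18 | (2E,6R,7S,8E,12S,13Z)-12-(tert-butyldimethylsilyloxy)-7-hydroxy-3,13-dimethyl-6-(prop-1-en-2-yl)-9-[(triethylsilyloxy)methyl]-14-(tributylstannyl)tetradeca-2,8,13-trien-1-yl acetate | CC(=O)OC/C=C(\C)CC[C@H](C(C)=C)[C@@H](O)/C=C(CO[Si](CC)(CC)CC)\CC[C@H](O[Si](C)(C)C(C)(C)C)/C(C)=C\[Sn](CCCC)(CCCC)CCCC | intermediate
19 | (2E,6R,7S,8E,12S,13Z)-12-(tert-butyldimethylsilyloxy)-3,13-dimethyl-6-(prop-1-en-2-yl)-7-(triethylsilyloxy)-9-[(triethylsilyloxy)methyl]-14-(tributylstannyl)tetradeca-2,8,13-trien-1-yl acetate | CC(=O)OC/C=C(\C)CC[C@H](C(C)=C)[C@@H](O[Si](CC)(CC)CC)/C=C(CO[Si](CC)(CC)CC)\CC[C@H](O[Si](C)(C)C(C)(C)C)/C(C)=C\[Sn](CCCC)(CCCC)CCCC | intermediate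
20 | (2E,6R,7S,8E,12S,13Z)-12-(tert-butyldimethylsilyloxy)-3,13-dimethyl-6-(prop-1-en-2-yl)-7-(triethylsilyloxy)-9-[(triethylsilyloxy)methyl]-14-(tributylstannyl)tetradeca-2,8,13-trien-1-ol | OC/C=C(\C)CC[C@H](C(C)=C)[C@@H](O[Si](CC)(CC)CC)/C=C(CO[Si](CC)(CC)CC)\CC[C@H](O[Si](C)(C)C(C)(C)C)/C(C)=C\[Sn](CCCC)(CCCC)CCCC | intermediate
21 | (2E,6R,7S,8E,12S,13Z)-12-(tert-butyldimethylsilyloxy)-3,13-dimethyl-6-(prop-1-en-2-yl)-7-(triethylsilyloxy)-9-[(triethylsilyloxy)methyl]-14-(tributylstannyl)tetradeca-2,8,13-trien-1-yl methanesulfonate | CS(=O)(=O)OC/C=C(\C)CC[C@H](C(C)=C)[C@@H](O[Si](CC)(CC)CC)/C=C(CO[Si](CC)(CC)CC)\CC[C@H](O[Si](C)(C)C(C)(C)C)/C(C)=C\[Sn](CCCC)(CCCC)CCCC | intermediate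
22 | (2E,6R,7S,8E,12S,13Z)-12-(tert-butyldimethylsilyloxy)-1-chloro-3,13-dimethyl-6-(prop-1-en-2-yl)-7-(triethylsilyloxy)-9-[(triethylsilyloxy)methyl]-14-(tributylstannyl)tetradeca-2,8,13-triene (seco chloride stannane) | ClC/C=C(\C)CC[C@H](C(C)=C)[C@@H](O[Si](CC)(CC)CC)/C=C(CO[Si](CC)(CC)CC)\CC[C@H](O[Si](C)(C)C(C)(C)C)/C(C)=C\[Sn](CCCC)(CCCC)CCCC | intermediate
23 | (1R,4E,7Z,9S,12E,14S)-9-(tert-butyldimethylsilyloxy)-4,8-dimethyl-1-(prop-1-en-2-yl)-14-(triethylsilyloxy)-12-[(triethylsilyloxy)methyl]cyclotetradeca-4,7,12-triene (ring numbering of the text) | C=C(C)[C@H]1CC/C(C)=C/C/C=C(/C)[C@@H](O[Si](C)(C)C(C)(C)C)CC/C(CO[Si](CC)(CC)CC)=C\[C@@H]1O[Si](CC)(CC)CC | intermediate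
24 | (1R,4E,7Z,9S,12E,14S)-9-(tert-butyldimethylsilyloxy)-12-(hydroxymethyl)-4,8-dimethyl-1-(prop-1-en-2-yl)cyclotetradeca-4,7,12-trien-14-ol | C=C(C)[C@H]1CC/C(C)=C/C/C=C(/C)[C@@H](O[Si](C)(C)C(C)(C)C)CC/C(CO)=C\[C@@H]1O | intermediate
25 | (1R,4E,7Z,9S,12E,14S)-12-(acetoxymethyl)-9-(tert-butyldimethylsilyloxy)-4,8-dimethyl-1-(prop-1-en-2-yl)cyclotetradeca-4,7,12-trien-14-yl acetate | C=C(C)[C@H]1CC/C(C)=C/C/C=C(/C)[C@@H](O[Si](C)(C)C(C)(C)C)CC/C(COC(C)=O)=C\[C@@H]1OC(C)=O | intermediate
26 | (1R,4E,7Z,9S,12E,14S)-12-(acetoxymethyl)-9-hydroxy-4,8-dimethyl-1-(prop-1-en-2-yl)cyclotetradeca-4,7,12-trien-14-yl acetate | C=C(C)[C@H]1CC/C(C)=C/C/C=C(/C)[C@@H](O)CC/C(COC(C)=O)=C\[C@@H]1OC(C)=O | target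

## Step count and least certain steps

Total: 18 steps. Longest linear sequence: 14 steps (from 4 to 26: steps 3–6 and 9–18).

Step 15 (key step). The most likely failure is slow transmetalation of the hindered Z-alkenylstannane, whose tin is cis to the silyloxy-bearing C9, at the high dilution needed for cyclisation. Protodestannylation, intermolecular coupling and syn/anti isomerisation of the π-allyl complex (loss of the 4E geometry) could then compete. Fallback: the C6–C7 bond is made between two molecules and the ring is closed at C1–C14 instead, setting out from 16 and 2 and returning at 23. The allylic acetate of 2 is coupled with the stannane of 16 at normal concentration (Pd(dba)2, LiCl, DMF, 40 °C) to give (2E,6S,7Z,10E,14E)-6-(tert-butyldimethylsilyloxy)-16-hydroxy-7,11,15-trimethyl-3-[(triethylsilyloxy)methyl]hexadeca-2,7,10,14-tetraenal F1. Appel bromination (CBr4, PPh3, CH2Cl2, 0 °C) gives the 16-bromo analogue F2. An intramolecular chromium-mediated allylation of the enal (CrCl2, the same chiral ligand, THF, high dilution) should close the ring through the same chair transition state to the macrocyclic C14 alcohol F3. Silylation (TESCl, imidazole, DMF) gives 23.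

Step 11. The risk is poor facial selectivity, because the only stereocentre of 16 is remote and allyl halides substituted at both the β- and γ-carbons are less studied in ligand-controlled chromium allylations than allyl or crotyl halides. The anti relationship itself is secure. Fallback: Lewis-base-catalysed addition of an allyltrichlorosilane, setting out from 3 and 16 and returning at 18. Treating 3 with HSiCl3, CuCl (cat.) and i-Pr2NEt in Et2O gives [(2E,6E)-8-acetoxy-2,6-dimethylocta-2,6-dien-1-yl]trichlorosilane F4. F4 adds to 16 in the presence of a chiral bis-phosphoramide catalyst and i-Pr2NEt in CH2Cl2 at −78 °C through a closed chair transition state at hexacoordinate silicon, which again gives the anti product 18 from the E-allyl unit.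

Step 5. The risk is erosion of enantioselectivity by a racemic background addition promoted by residual magnesium salts, and partial Z to E isomerisation of the enal before it is consumed. Fallback: alkynylation and reduction, setting out from 7 and returning at 8. Zinc alkynylide addition with the appropriate ProPhenol antipode (Me2Zn, trimethylsilylacetylene, toluene, 0 °C), a reaction type that is well established for enals, gives (3S,4Z)-4-methyl-5-(tributylstannyl)-1-(trimethylsilyl)pent-4-en-1-yn-3-ol F5. K2CO3 in MeOH removes the C-silyl group to give (3S,4Z)-4-methyl-5-(tributylstannyl)pent-4-en-1-yn-3-ol F6. Hydroxyl-directed reduction of the terminal alkyne with NaAlH2(OCH2CH2OCH3)2 in THF gives 8.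

Step 9. The risk is competing transmetalation from tin, so that the stannane couples with the alkenyl iodide, and protodestannylation under aqueous base. Fallback: an iron-catalysed Grignard coupling that has no tin-transfer pathway, setting out from 9 and returning at 15. Hydroboration of 9 with 9-BBN-H and oxidation with NaBO3·4H2O gives (3S,4Z)-3-(tert-butyldimethylsilyloxy)-4-methyl-5-(tributylstannyl)pent-4-en-1-ol F7. CBr4 and PPh3 convert it into the primary bromide F8, and magnesium in THF gives the Grignard reagent F9. F9 is coupled with 13, taken as its magnesium alkoxide after one equivalent of MeMgBr, under Fe(acac)3 catalysis in THF/NMP at 0 °C with retention of the alkene geometry, to give 15.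

Step 3. The risk is incomplete C-stannylation of the chelated alkenylmagnesium species 5, through stannylation at oxygen or consumption of the chlorostannane by excess MeMgBr. Fallback: halogen trapping and lithium–tin exchange, setting out from 4 and returning at 6. The same carbomagnesiation is quenched with iodine to give (2Z)-3-iodo-2-methylprop-2-en-1-ol F10, an isolable and well-behaved compound. F10 is converted with t-BuLi (3.2 equiv, Et2O, −78 °C) into the lithium alkoxide alkenyllithium and quenched with Bu3SnCl to give 6.

## Further compounds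

F1 | step 15 | (2E,6S,7Z,10E,14E)-6-(tert-butyldimethylsilyloxy)-16-hydroxy-7,11,15-trimethyl-3-[(triethylsilyloxy)methyl]hexadeca-2,7,10,14-tetraenal | OC/C(C)=C/CC/C(C)=C/C/C=C(/C)[C@@H](O[Si](C)(C)C(C)(C)C)CC/C(CO[Si](CC)(CC)CC)=C\C=O
F2 | step 15 | (2E,6S,7Z,10E,14E)-16-bromo-6-(tert-butyldimethylsilyloxy)-7,11,15-trimethyl-3-[(triethylsilyloxy)methyl]hexadeca-2,7,10,14-tetraenal | BrC/C(C)=C/CC/C(C)=C/C/C=C(/C)[C@@H](O[Si](C)(C)C(C)(C)C)CC/C(CO[Si](CC)(CC)CC)=C\C=O
F3 | step 15 | (1R,4E,7Z,9S,12E,14S)-9-(tert-butyldimethylsilyloxy)-4,8-dimethyl-1-(prop-1-en-2-yl)-12-[(triethylsilyloxy)methyl]cyclotetradeca-4,7,12-trien-14-ol | C=C(C)[C@H]1CC/C(C)=C/C/C=C(/C)[C@@H](O[Si](C)(C)C(C)(C)C)CC/C(CO[Si](CC)(CC)CC)=C\[C@@H]1O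
F4 | step 11 | [(2E,6E)-8-acetoxy-2,6-dimethylocta-2,6-dien-1-yl]trichlorosilane | CC(=O)OC/C=C(\C)CC/C=C(\C)C[Si](Cl)(Cl)Cl
F5 | step 5 | (3S,4Z)-4-methyl-5-(tributylstannyl)-1-(trimethylsilyl)pent-4-en-1-yn-3-ol | C[Si](C)(C)C#C[C@H](O)/C(C)=C\[Sn](CCCC)(CCCC)CCCC
F6 | step 5 | (3S,4Z)-4-methyl-5-(tributylstannyl)pent-4-en-1-yn-3-ol | C#C[C@H](O)/C(C)=C\[Sn](CCCC)(CCCC)CCCC
F7 | step 9 | (3S,4Z)-3-(tert-butyldimethylsilyloxy)-4-methyl-5-(tributylstannyl)pent-4-en-1-ol | OCC[C@H](O[Si](C)(C)C(C)(C)C)/C(C)=C\[Sn](CCCC)(CCCC)CCCC
F8 | step 9 | (3S,4Z)-1-bromo-3-(tert-butyldimethylsilyloxy)-4-methyl-5-(tributylstannyl)pent-4-ene | BrCC[C@H](O[Si](C)(C)C(C)(C)C)/C(C)=C\[Sn](CCCC)(CCCC)CCCC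
F9 | step 9 | [(3S,4Z)-3-(tert-butyldimethylsilyloxy)-4-methyl-5-(tributylstannyl)pent-4-en-1-yl]magnesium bromide | Br[Mg]CC[C@H](O[Si](C)(C)C(C)(C)C)/C(C)=C\[Sn](CCCC)(CCCC)CCCC
F10 | step 3 | (2Z)-3-iodo-2-methylprop-2-en-1-ol | C/C(CO)=C/I
A1 | alternative 1 | 14-membered propargylic alcohol with C12–C13 alkyne | C=C(C)[C@H]1CC/C(C)=C/C/C=C(/C)[C@@H](O[Si](C)(C)C(C)(C)C)CCC#C[C@@H]1O
A2 | alternative 1 | 17-membered propargyl allyl ether | O1CC#CCC[C@H](O[Si](C)(C)C(C)(C)C)/C(C)=C\C/C=C(\C)CC/C=C(\C)C1
A3 | alternative 2 | 14-membered ring C2-carboxylic acid (C2 configuration open) | C=C(C)[C@H]1C(C(=O)O)C/C(C)=C/C/C=C(/C)[C@@H](O[Si](C)(C)C(C)(C)C)CC/C(CO[Si](CC)(CC)CC)=C\[C@@H]1O[Si](CC)(CC)CC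
A4 | alternative 2 | 18-membered lactone | O=C1CC/C(C)=C/C/C=C(/C)[C@@H](O[Si](C)(C)C(C)(C)C)CC/C(CO[Si](CC)(CC)CC)=C\[C@H](O[Si](CC)(CC)CC)/C=C(\C)CO1
A5 | alternative 3 | macrocyclic E-enoate with methyl ester on C12 | C=C(C)[C@H]1CC/C(C)=C/C/C=C(/C)[C@@H](O[Si](C)(C)C(C)(C)C)CC/C(C(=O)OC)=C\[C@@H]1O[Si](CC)(CC)CC
A6 | alternative 3 | seco C13 aldehyde C12 phosphonoacetate | O=C[C@H](O[Si](CC)(CC)CC)[C@@H](C(C)=C)CC/C(C)=C/C/C=C(/C)[C@@H](O[Si](C)(C)C(C)(C)C)CCC(C(=O)OC)P(=O)(OCC)OCC
A7 | alternative 3 | (S)-limonene | CC1=CC[C@H](CC1)C(C)=C
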